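## Retrosynthetic overview

1. Target 13 ← 12 ← 11: the last two steps only unmask phenols (hydrogenolysis of the ring B benzyl ether, then chelation-controlled O-demethylation at C5).
2. 11 ← diazoketone 10: the C2–C3 bond, ring C and the C2 stereocentre are made together by enantioselective rhodium carbene insertion into the benzylic C–H bond next to O1. Ring C is the only ring formed; rings A and B come from the starting materials.
3. Feature used: C2 is a benzylic CH that carries ring B and is bonded to the ring oxygen O1, and C3 lies between C2 and the C4 carbonyl on ring A. C2 can therefore be the OCH2 of an aryl benzyl ether and C3 the carbene carbon of an aryl diazomethyl ketone.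
4. 10 ← trifluoroacetyl ketone 9 ← methyl ketone 8 (diazo transfer) ← phenol 4 (ring A) + benzylic alcohol 7 (ring B) by Mitsunobu etherification, which forms O1–CH2.
5. 4 ← 3,4,5-trimethoxyphenol 1 (C-acetylation, bromination, copper-catalysed methoxylation); 7 ← 2-hydroxy-6-methoxybenzaldehyde 5 (benzylation, reduction).

Key step: step 9

The enantiomer of Rh2(PTTL)4 in step 9 is chosen to deliver (2S).

## Route

Step 1
Reactants: 1 3,4,5-trimethoxyphenol
Product: 2 1-(2-hydroxy-4,5,6-trimethoxyphenyl)ethanone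
Conditions: AcOH, BF3·OEt2, 90 °C
Reagents that add atoms: acetic acid, CC(=O)O
Why: Friedel–Crafts C-acetylation of an electron-rich phenol; the two free ring positions of 1 are equivalent and both ortho to OH, and the hydrogen-bonded product ketone is deactivated towards a second acylation.

Step 2
Reactants: 2 1-(2-hydroxy-4,5,6-trimethoxyphenyl)ethanone
Product: 3 1-(3-bromo-2-hydroxy-4,5,6-trimethoxyphenyl)ethanone
Conditions: NBS, MeCN, 0 °C to rt
Reagents that add atoms: N-bromosuccinimide, O=C1CCC(=O)N1Br
Why: Electrophilic aromatic bromination; the single remaining ring C–H is ortho to the phenol OH and para to a methoxy group, so ring substitution should be much faster than α-bromination of the ketone.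

Step 3
Reactants: 3 1-(3-bromo-2-hydroxy-4,5,6-trimethoxyphenyl)ethanone
Product: 4 1-(2-hydroxy-3,4,5,6-tetramethoxyphenyl)ethanone
Conditions: NaOMe (excess), CuBr (20 mol%), DMF/MeOH, 110 °C; dilute aq HCl work-up
Reagents that add atoms: sodium methoxide, [Na+].[O-]C
Why: Ullmann-type copper-catalysed methoxylation of an aryl bromide, a standard way to turn o-bromophenols into o-methoxyphenols; the phenoxide formed under the conditions and the hindered, electron-rich methyl ketone should tolerate methoxide.

Step 4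
Reactants: 5 2-hydroxy-6-methoxybenzaldehyde
Product: 6 2-(benzyloxy)-6-methoxybenzaldehyde
Conditions: BnBr, K2CO3, DMF, 60 °C
Reagents that add atoms: benzyl bromide, BrCc1ccccc1
Why: Williamson ether synthesis; benzyl is chosen for the ring B phenol because it is inert to hydride, base and the carbene, whereas an aryl silyl ether ortho to the benzylic carbon could migrate to the benzylic alkoxide in step 5.

Step 5
Reactants: 6 2-(benzyloxy)-6-methoxybenzaldehyde
Product: 7 [2-(benzyloxy)-6-methoxyphenyl]methanol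
Conditions: NaBH4, MeOH, 0 °C
Reagents that add atoms: none
Why: Hydride reduction of an aryl aldehyde to the primary benzylic alcohol; the ethers are untouched.

Step 6
Reactants: 4 1-(2-hydroxy-3,4,5,6-tetramethoxyphenyl)ethanone; 7 [2-(benzyloxy)-6-methoxyphenyl]methanol
Product: 8 1-{2-[(2-(benzyloxy)-6-methoxyphenyl)methoxy]-3,4,5,6-tetramethoxyphenyl}ethanone
Conditions: PPh3, DIAD, THF, 0 °C to rt
Reagents that add atoms: none
Why: Mitsunobu etherification: the chelated phenol of 4 is acidic enough to protonate the betaine and its phenoxide displaces the oxyphosphonium of the primary benzylic alcohol, and since ring A of 4 carries no free carbon only O-alkylation is possible; the labile 2,6-dioxygenated benzyl halide is never handled.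

Step 7
Reactants: 8 1-{2-[(2-(benzyloxy)-6-methoxyphenyl)methoxy]-3,4,5,6-tetramethoxyphenyl}ethanone
Product: 9 1-{2-[(2-(benzyloxy)-6-methoxyphenyl)methoxy]-3,4,5,6-tetramethoxyphenyl}-4,4,4-trifluorobutane-1,3-dione (used crude)
Conditions: LiN(SiMe3)2, THF, −78 °C; CF3CO2CH2CF3, −78 °C; cold dilute aq HCl quench
Reagents that add atoms: 2,2,2-trifluoroethyl trifluoroacetate, O=C(OCC(F)(F)F)C(F)(F)F
Why: Claisen condensation of the only possible lithium enolate of 8 with an activated trifluoroacetate; it activates the methyl ketone for diazo transfer without the strong acid of an acid chloride route, which the acid-labile 2,6-dioxygenated benzyl ether would not survive.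

Step 8
Reactants: 9 1-{2-[(2-(benzyloxy)-6-methoxyphenyl)methoxy]-3,4,5,6-tetramethoxyphenyl}-4,4,4-trifluorobutane-1,3-dione
Product: 10 2-diazo-1-{2-[(2-(benzyloxy)-6-methoxyphenyl)methoxy]-3,4,5,6-tetramethoxyphenyl}ethanone
Conditions: MsN3, Et3N, H2O, MeCN, rt
Reagents that add atoms: methanesulfonyl azide, CS(=O)(=O)N=[N+]=[N-]
Why: Regitz-type detrifluoroacetylative diazo transfer: the enolate of the 1,3-diketone adds to the sulfonyl azide and the triazoline fragments with loss of the trifluoroacetyl group as the N-sulfonyl amide, leaving the diazomethyl ketone.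

Step 9
Reactants: 10 2-diazo-1-{2-[(2-(benzyloxy)-6-methoxyphenyl)methoxy]-3,4,5,6-tetramethoxyphenyl}ethanone
Product: 11 (2S)-2-[2-(benzyloxy)-6-methoxyphenyl]-5,6,7,8-tetramethoxychroman-4-one
Conditions: Rh2(PTTL)4 [dirhodium tetrakis(N-phthaloyl-tert-leucinate)] (2 mol%, the enantiomer that gives 11), CH2Cl2, 0 °C, slow addition of 10
Reagents that add atoms: none
Why: Rh2(PTTL)4 (divalent rhodium) expels N2 from 10 to give an electrophilic rhodium ketocarbene at C3, which inserts into one benzylic C–H bond of the O1–CH2 group through a three-centre, hydride-transfer-like transition state and so forms C2–C3. The closest known reaction type is the chiral dirhodium carboxylate-catalysed intramolecular C–H insertion of o-alkoxyaryl diazomethyl ketones into the ether α-C–H bond, which gives chroman-4-ones. Ring C closes by 1,6-insertion (C3–C4–C4a–C8a–O1–C2); the 1,5 position is O1 itself, so no five-membered C–H insertion can compete. The C2 stereocentre is set under catalyst control: the chiral pocket formed by the four N-phthaloyl-tert-leucinate ligands distinguishes the two enantiotopic benzylic hydrogens, with the ligand enantiomer selected to give (2S). The step needs chemoselectivity for this C–H bond over attack of the carbene on the O1 lone pair (oxonium ylide, then 1,2-benzyl shift) and over insertion into the methyl C–H bonds of the other ortho methoxy group; the benzylic C–H bond is secondary and made hydridic by O1 and by the 2,6-dioxygenated ring B, whereas the methoxy C–H bonds are primary and a methoxy-derived ylide has no easy onward path. A bulky carboxylate catalyst in non-coordinating CH2Cl2, low temperature and slow addition of 10 should favour insertion over ylide formation and carbene dimerisation.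

Step 10
Reactants: 11 (2S)-2-[2-(benzyloxy)-6-methoxyphenyl]-5,6,7,8-tetramethoxychroman-4-one
Product: 12 (2S)-2-(2-hydroxy-6-methoxyphenyl)-5,6,7,8-tetramethoxychroman-4-one
Conditions: H2 (1 atm), Pd/C, EtOAc, rt
Reagents that add atoms: none
Why: Catalytic hydrogenolysis of an aryl benzyl ether under neutral conditions; the primary O-benzyl group is cleaved much faster than the hindered secondary benzylic C2–O1 bond or the electron-rich aryl ketone, and C2 is not touched.

Step 11
Reactants: 12 (2S)-2-(2-hydroxy-6-methoxyphenyl)-5,6,7,8-tetramethoxychroman-4-one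
Product: 13 (2S)-5-hydroxy-2-(2-hydroxy-6-methoxyphenyl)-6,7,8-trimethoxychroman-4-one
Conditions: BCl3 (2.5 equiv), CH2Cl2, −78 to 0 °C; H2O
Reagents that add atoms: none
Why: Chelation-controlled Lewis acid ether cleavage: BCl3 held between the C4 carbonyl and the peri 5-methoxy oxygen activates that methyl group for attack by chloride, while the non-chelated methoxy groups on rings A and B stay intact at or below 0 °C and the C2 stereocentre is not involved.

## Compound list

1 | 3,4,5-trimethoxyphenol | COc1cc(O)cc(OC)c1OC | starting material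
2 | 1-(2-hydroxy-4,5,6-trimethoxyphenyl)ethanone | CC(=O)c1c(O)cc(OC)c(OC)c1OC | intermediate
3 | 1-(3-bromo-2-hydroxy-4,5,6-trimethoxyphenyl)ethanone | CC(=O)c1c(O)c(Br)c(OC)c(OC)c1OC | intermediate
4 | 1-(2-hydroxy-3,4,5,6-tetramethoxyphenyl)ethanone | CC(=O)c1c(O)c(OC)c(OC)c(OC)c1OC | intermediate
5 | 2-hydroxy-6-methoxybenzaldehyde | COc1cccc(O)c1C=O | starting material
6 | 2-(benzyloxy)-6-methoxybenzaldehyde | COc1cccc(OCc2ccccc2)c1C=O | intermediate
7 | [2-(benzyloxy)-6-methoxyphenyl]methanol | COc1cccc(OCc2ccccc2)c1CO | intermediate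
8 | 1-{2-[(2-(benzyloxy)-6-methoxyphenyl)methoxy]-3,4,5,6-tetramethoxyphenyl}ethanone | CC(=O)c1c(OCc2c(OC)cccc2OCc2ccccc2)c(OC)c(OC)c(OC)c1OC | intermediate
9 | 1-{2-[(2-(benzyloxy)-6-methoxyphenyl)methoxy]-3,4,5,6-tetramethoxyphenyl}-4,4,4-trifluorobutane-1,3-dione | O=C(CC(=O)C(F)(F)F)c1c(OCc2c(OC)cccc2OCc2ccccc2)c(OC)c(OC)c(OC)c1OC | intermediate
10 | 2-diazo-1-{2-[(2-(benzyloxy)-6-methoxyphenyl)methoxy]-3,4,5,6-tetramethoxyphenyl}ethanone | [N-]=[N+]=CC(=O)c1c(OCc2c(OC)cccc2OCc2ccccc2)c(OC)c(OC)c(OC)c1OC | intermediate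
11 | (2S)-2-[2-(benzyloxy)-6-methoxyphenyl]-5,6,7,8-tetramethoxychroman-4-one | COc1cccc(OCc2ccccc2)c1[C@@H]1CC(=O)c2c(OC)c(OC)c(OC)c(OC)c2O1 | intermediate
12 | (2S)-2-(2-hydroxy-6-methoxyphenyl)-5,6,7,8-tetramethoxychroman-4-one | COc1cccc(O)c1[C@@H]1CC(=O)c2c(OC)c(OC)c(OC)c(OC)c2O1 | intermediate
13 | (2S)-5-hydroxy-2-(2-hydroxy-6-methoxyphenyl)-6,7,8-trimethoxychroman-4-one | COc1cccc(O)c1[C@@H]1CC(=O)c2c(O)c(OC)c(OC)c(OC)c2O1 | target

## Step count and risks

Total step count: 11. Longest linear sequence: 9 steps (steps 1, 2, 3, 6, 7, 8, 9, 10, 11).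

Steps most likely to fail:

**Step 9.** The carbene may be intercepted by the O1 lone pair, with 1,2-benzyl shift of the resulting oxonium ylide, or the catalyst may discriminate the two enantiotopic benzylic hydrogens poorly. The fallback sets out from 4 and 6 and returns at 11. Claisen–Schmidt condensation of ketone 4 with aldehyde 6 (KOH, EtOH, rt) should give the chalcone (E)-3-[2-(benzyloxy)-6-methoxyphenyl]-1-(2-hydroxy-3,4,5,6-tetramethoxyphenyl)prop-2-en-1-one F1. Intramolecular oxa-Michael addition (NaOAc, EtOH, reflux) should then close ring C to racemic 2-[2-(benzyloxy)-6-methoxyphenyl]-5,6,7,8-tetramethoxychroman-4-one F2. Preparative HPLC on a polysaccharide chiral stationary phase would separate the (2S) enantiomer, which is 11, from (2R)-2-[2-(benzyloxy)-6-methoxyphenyl]-5,6,7,8-tetramethoxychroman-4-one F3, which is set aside.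

**Step 11.** The Lewis acid may ionise the C2–O1 bond, helped by the electron-rich ring B, with reclosure from either face and erosion of the C2 configuration; further ether cleavage at C6 may follow once the C5 oxygen is boron-bound. The fallback sets out from 4, uses 7, and returns at 13; it moves the peri demethylation ahead of the stereocentre and leaves no Lewis acid step after C2 is set.
- BCl3 (CH2Cl2, −78 to 0 °C) on 4 should give 1-(2,6-dihydroxy-3,4,5-trimethoxyphenyl)ethanone F4.
- Mitsunobu mono-etherification with 7 (PPh3, DIAD, THF; the second OH stays hydrogen-bonded to the carbonyl) should give 1-{2-[(2-(benzyloxy)-6-methoxyphenyl)methoxy]-6-hydroxy-3,4,5-trimethoxyphenyl}ethanone F5.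
- Silylation (iPr3SiOTf, 2,6-lutidine, CH2Cl2) should give 1-{2-[(2-(benzyloxy)-6-methoxyphenyl)methoxy]-3,4,5-trimethoxy-6-[(triisopropylsilyl)oxy]phenyl}ethanone F6.
- Trifluoroacetylation as in step 7 should give 1-{2-[(2-(benzyloxy)-6-methoxyphenyl)methoxy]-3,4,5-trimethoxy-6-[(triisopropylsilyl)oxy]phenyl}-4,4,4-trifluorobutane-1,3-dione F7, and diazo transfer as in step 8 should give 2-diazo-1-{2-[(2-(benzyloxy)-6-methoxyphenyl)methoxy]-3,4,5-trimethoxy-6-[(triisopropylsilyl)oxy]phenyl}ethanone F8.
- Rh2(PTTL)4-catalysed insertion as in step 9 (catalyst enantiomer chosen for the C2 configuration) should give (2S)-2-[2-(benzyloxy)-6-methoxyphenyl]-6,7,8-trimethoxy-5-[(triisopropylsilyl)oxy]chroman-4-one F9; the silyl ether offers no C–H bond next to oxygen.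
- Bu4NF buffered with AcOH (THF, 0 °C) should give (2S)-2-[2-(benzyloxy)-6-methoxyphenyl]-5-hydroxy-6,7,8-trimethoxychroman-4-one F10, and hydrogenolysis (H2, Pd/C, EtOAc) should give 13.

**Step 6.** O-alkylation of the doubly flanked, hydrogen-bonded phenol may be slow, so that the activated alcohol is consumed by the reduced azodicarboxylate instead. The fallback sets out from 7 and returns at 8. PBr3 (Et2O, 0 °C) should convert 7 into 1-(benzyloxy)-2-(bromomethyl)-3-methoxybenzene F11, which is used at once to alkylate phenol 4 (K2CO3, DMF, rt; Williamson ether synthesis) to give 8.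

## Further compounds

F1 | step 9 | (E)-3-[2-(benzyloxy)-6-methoxyphenyl]-1-(2-hydroxy-3,4,5,6-tetramethoxyphenyl)prop-2-en-1-one | COc1cccc(OCc2ccccc2)c1/C=C/C(=O)c1c(O)c(OC)c(OC)c(OC)c1OC
F2 | step 9 | racemic 2-[2-(benzyloxy)-6-methoxyphenyl]-5,6,7,8-tetramethoxychroman-4-one | COc1cccc(OCc2ccccc2)c1C1CC(=O)c2c(OC)c(OC)c(OC)c(OC)c2O1
F3 | step 9 | (2R)-2-[2-(benzyloxy)-6-methoxyphenyl]-5,6,7,8-tetramethoxychroman-4-one | COc1cccc(OCc2ccccc2)c1[C@H]1CC(=O)c2c(OC)c(OC)c(OC)c(OC)c2O1
F4 | step 11 | 1-(2,6-dihydroxy-3,4,5-trimethoxyphenyl)ethanone | CC(=O)c1c(O)c(OC)c(OC)c(OC)c1O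
F5 | step 11 | 1-{2-[(2-(benzyloxy)-6-methoxyphenyl)methoxy]-6-hydroxy-3,4,5-trimethoxyphenyl}ethanone | CC(=O)c1c(O)c(OC)c(OC)c(OC)c1OCc1c(OC)cccc1OCc1ccccc1
F6 | step 11 | 1-{2-[(2-(benzyloxy)-6-methoxyphenyl)methoxy]-3,4,5-trimethoxy-6-[(triisopropylsilyl)oxy]phenyl}ethanone | CC(=O)c1c(O[Si](C(C)C)(C(C)C)C(C)C)c(OC)c(OC)c(OC)c1OCc1c(OC)cccc1OCc1ccccc1
F7 | step 11 | 1-{2-[(2-(benzyloxy)-6-methoxyphenyl)methoxy]-3,4,5-trimethoxy-6-[(triisopropylsilyl)oxy]phenyl}-4,4,4-trifluorobutane-1,3-dione | O=C(CC(=O)C(F)(F)F)c1c(O[Si](C(C)C)(C(C)C)C(C)C)c(OC)c(OC)c(OC)c1OCc1c(OC)cccc1OCc1ccccc1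
F8 | step 11 | 2-diazo-1-{2-[(2-(benzyloxy)-6-methoxyphenyl)methoxy]-3,4,5-trimethoxy-6-[(triisopropylsilyl)oxy]phenyl}ethanone | [N-]=[N+]=CC(=O)c1c(O[Si](C(C)C)(C(C)C)C(C)C)c(OC)c(OC)c(OC)c1OCc1c(OC)cccc1OCc1ccccc1
F9 | step 11 | (2S)-2-[2-(benzyloxy)-6-methoxyphenyl]-6,7,8-trimethoxy-5-[(triisopropylsilyl)oxy]chroman-4-one | COc1cccc(OCc2ccccc2)c1[C@@H]1CC(=O)c2c(O[Si](C(C)C)(C(C)C)C(C)C)c(OC)c(OC)c(OC)c2O1
F10 | step 11 | (2S)-2-[2-(benzyloxy)-6-methoxyphenyl]-5-hydroxy-6,7,8-trimethoxychroman-4-one | COc1cccc(OCc2ccccc2)c1[C@@H]1CC(=O)c2c(O)c(OC)c(OC)c(OC)c2O1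
F11 | step 6 | 1-(benzyloxy)-2-(bromomethyl)-3-methoxybenzene | COc1cccc(OCc2ccccc2)c1CBr
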